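**Plan**

1. Retrosynthesis first cuts the two C6–O ester bonds, giving two molecules of (−)-incarvilline and (2E,6E)-2,6-dimethylocta-2,6-dienedioic acid (from geranyl acetate by allylic and aldehyde oxidations).
2. In incarvilline the N-methyl nitrogen lies between two ring methylenes, C1 and C3, of the piperidine. Taking N out and joining C1 to a C3 carbonyl contracts that ring to a cis-fused cyclopentanone whose methyl-bearing C4 is alpha to the carbonyl.
3. This cyclopentanone is a Pauson–Khand retron: C3 is CO, C4(Me)=C4a comes from a 2-butynyl unit and C1/C7a from a vinyl group, so both carbocycles come from (3S,4R)-3-methyloct-1-en-6-yn-4-ol.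
4. Forward: crotylboration of pent-3-ynal, acylation, carbonylative [2+2+1] bicyclisation, hydrogenation, nitrone formation, photochemical nitrogen insertion that enlarges the cyclopentanone to the N-methyl piperidinone, LiAlH4 reduction (which also removes the C3 carbonyl helper), twofold esterification.
5. Stereochemistry: C6 and C7 from reagent-controlled (E)-crotylboration, C7a from exo-selective alkene insertion, C4 and C4a from convex-face hydrogenation; ring enlargement, reduction and esterification conserve them. Both alkene geometries come from the geranyl skeleton.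

Key step: step 7

Remarks: ring positions are named throughout with the cyclopenta[c]pyridine numbering of incarvilline (C1, N2, C3, C4, C4a, C5, C6, C7, C7a), also for the carbocyclic precursors; in the twofold steps 11, 12 and 13 both ends react alike under the same conditions, so half-converted species are not numbered.

**Route**

Step 1
Reactants: 1 pent-3-yn-1-ol
Product: 2 pent-3-ynal
Conditions: DMP (1.2 equiv), CH2Cl2, 0 °C to rt; filtration through silica (pentane/Et2O), cold concentration, used at once
Reagents that add atoms: none
Why: Dess–Martin oxidation converts the primary alcohol to the aldehyde under neutral, non-basic conditions, which should suppress prototropic isomerisation of the beta,gamma-alkynyl aldehyde to the allenyl aldehyde; no stereocentre is involved.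

Step 2
Reactants: 2 pent-3-ynal
Product: 3 (3S,4R)-3-methyloct-1-en-6-yn-4-ol
Conditions: trans-2-butene, KOtBu, n-BuLi, THF, −78 to −45 °C; (−)-Ipc2BOMe [from (+)-alpha-pinene], then BF3·OEt2, −78 °C; 2, −78 °C; NaOH, H2O2, 0 °C to rt
Reagents that add atoms: trans-2-butene, C/C=C/C, transferred as (E)-crotyldiisopinocampheylborane, C/C=C/CB([C@@H]1C[C@@H]2C[C@H]([C@H]1C)C2(C)C)[C@@H]1C[C@@H]2C[C@H]([C@H]1C)C2(C)C
Why: Brown asymmetric crotylboration through a closed chair transition state: the (E)-crotyl geometry sets the anti relationship of C3 and C4, and the isopinocampheyl groups derived from (+)-alpha-pinene direct attack to the Si face of the aldehyde, which should give the 3S,4R adduct.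

Step 3
Reactants: 3 (3S,4R)-3-methyloct-1-en-6-yn-4-ol
Product: 4 (3S,4R)-3-methyloct-1-en-6-yn-4-yl pivalate
Conditions: PivCl, pyridine, DMAP (cat.), CH2Cl2, 0 °C to rt
Reagents that add atoms: pivaloyl chloride, CC(C)(C)C(=O)Cl
Why: DMAP-catalysed acylation of the secondary alcohol; the pivalate should survive carbonylation, hydrogenation, nitrone formation and 254 nm light, and is removed by the hydride of step 8, so no separate deprotection is needed.

Step 4
Reactants: 4 (3S,4R)-3-methyloct-1-en-6-yn-4-yl pivalate
Product: 5 (5R,6S,6aS)-3,6-dimethyl-2-oxo-1,2,4,5,6,6a-hexahydropentalen-5-yl pivalate (bicyclic enone; 6-methyl, 5-pivaloyloxy and H6a all cis)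
Conditions: Co2(CO)8 (10 mol %), tetramethylthiourea (60 mol %), CO (1 atm), benzene, 70 °C
Reagents that add atoms: carbon monoxide, [C-]#[O+]
Why: Catalytic intramolecular Pauson–Khand [2+2+1] reaction of the 1,6-enyne with CO builds both five-membered rings and the C3 carbonyl at once; in the alkene-insertion transition state the allylic methyl and the neighbouring pivaloyloxy group should take pseudo-equatorial positions on the convex face, which sets the new ring-fusion hydrogen cis to both.

Step 5
Reactants: 5 bicyclic enone
Product: 6 (1S,2R,3aR,4R,6aR)-1,4-dimethyl-5-oxooctahydropentalen-2-yl pivalate (cis-fused ketone; H4, H4a and H7a of the later alkaloid all cis)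
Conditions: H2 (1 atm), 10% Pd/C, EtOAc, rt
Reagents that add atoms: none
Why: Heterogeneous catalytic hydrogenation adds both hydrogens syn from the convex face that carries the ring-fusion hydrogen, because delivery from the other face would give a strained trans-fused diquinane, so the ring fusion becomes cis and the C4 methyl is pushed to the concave face; neutral conditions should avoid epimerisation of this kinetic alpha-methyl ketone.

Step 6
Reactants: 6 cis-fused ketone
Product: 7 (Z)-N-methyl ketonitrone of 6 (N-methyl syn to the C1 methylene, oxygen syn to C4)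
Conditions: MeNHOH·HCl, NaOAc, EtOH, 3 Å MS, rt
Reagents that add atoms: N-methylhydroxylamine hydrochloride, CNO.Cl
Why: Condensation of the ketone with N-methylhydroxylamine under acetate buffer gives the ketonitrone without enolising conditions; the isomer with the N-methyl group on the side of the unsubstituted C1 methylene and the small oxygen next to the C4 methyl should predominate for steric reasons.

Step 7
Reactants: 7 (Z)-N-methyl ketonitrone
Product: 9 (4R,4aR,6R,7S,7aR)-2,4,7-trimethyl-3-oxooctahydro-1H-cyclopenta[c]pyridin-6-yl pivalate (N-methyl lactam), via spiro-oxaziridine 8 (not isolated)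
Conditions: hν (254 nm, low-pressure Hg lamp, quartz), degassed MeCN, rt
Reagents that add atoms: none
Why: Excitation of the nitrone triggers a four-electron electrocyclisation to spiro-oxaziridine 8 with the nitrone geometry retained (N-methyl cis to the C1 methylene, nitrogen lone pair cis to C4); a second photon cleaves the weak N–O bond, and the ring bond C3–C1 that lies anti to the nitrogen lone pair shifts from carbon to nitrogen as C3=O forms, so nitrogen is inserted between C1 and C3. The closest known reaction type is the photochemical nitrone–oxaziridine–lactam rearrangement of cyclic ketone derivatives, whose regiochemistry follows the lone-pair rule and is complementary to the acid-mediated Beckmann and Schmidt reactions. The three-membered ring of 8 closes by electrocyclisation, and the piperidinone ring arises by a 1,2-shift of carbon to nitrogen (one-atom enlargement of the cyclopentanone, five to six), not by an end-to-end cyclisation. No stereocentre is created, and C4, C4a, C6, C7 and C7a are untouched, because the migrating carbon C1 is a methylene and no enolisable intermediate is formed. The step needs regioselectivity (C1 and not C4 must migrate), and this is secured by the C4 methyl group, which places the N-methyl on the methylene side in 7 so that the lone pair of 8 is anti to C3–C1; chemoselectivity should follow from the pivalate and the saturated skeleton being transparent at 254 nm.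

Step 8
Reactants: 9 N-methyl lactam
Product: 10 (4R,4aS,6R,7S,7aR)-2,4,7-trimethyloctahydro-1H-cyclopenta[c]pyridin-6-ol, (−)-incarvilline
Conditions: LiAlH4 (excess), THF, 0 °C to reflux; H2O, aq. NaOH work-up
Reagents that add atoms: none
Why: LiAlH4 reduces the tertiary lactam to the tertiary amine through the hemiaminal aluminate and iminium ion and at the same time cleaves the pivalate to the C6 alkoxide (amide and ester reduction), so (−)-incarvilline should result with all five stereocentres unchanged.

Step 9
Reactants: 11 geranyl acetate
Product: 12 (2E,6E)-8-hydroxy-3,7-dimethylocta-2,6-dien-1-yl acetate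
Conditions: SeO2 (0.3 equiv), t-BuOOH (3 equiv), salicylic acid (0.1 equiv), CH2Cl2, rt
Reagents that add atoms: tert-butyl hydroperoxide, CC(C)(C)OO (terminal oxidant; the oxygen is passed on through SeO2, O=[Se]=O)
Why: Catalytic SeO2 allylic oxidation (ene reaction followed by [2,3]-sigmatropic shift) attacks the more electron-rich terminal trisubstituted alkene at its (E)-methyl group and gives the (E)-allylic alcohol, while the alkene next to the acetate is deactivated.

Step 10
Reactants: 12 hydroxy acetate
Product: 13 (2E,6E)-2,6-dimethylocta-2,6-diene-1,8-diol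
Conditions: K2CO3 (cat.), MeOH, rt
Reagents that add atoms: none
Why: Base-catalysed transesterification with methanol removes the acetate without touching either trisubstituted alkene.

Step 11
Reactants: 13 diol
Product: 14 (2E,6E)-2,6-dimethylocta-2,6-dienedial
Conditions: activated MnO2 (excess), CH2Cl2, rt
Reagents that add atoms: none
Why: Activated MnO2 oxidises both primary allylic alcohols chemoselectively to the enals without E/Z isomerisation.

Step 12
Reactants: 14 dialdehyde
Product: 15 (2E,6E)-2,6-dimethylocta-2,6-dienedioic acid
Conditions: NaClO2, NaH2PO4, 2-methyl-2-butene, t-BuOH/H2O, 0 °C to rt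
Reagents that add atoms: sodium chlorite, [Na+].[O-]Cl=O
Why: Pinnick oxidation with a hypochlorite scavenger converts both enals into the enoic acids without attacking or isomerising the alkenes.

Step 13
Reactants: 10 (−)-incarvilline (2.1 equiv); 15 (2E,6E)-2,6-dimethylocta-2,6-dienedioic acid
Product: 16 bis[(4R,4aS,6R,7S,7aR)-2,4,7-trimethyloctahydro-1H-cyclopenta[c]pyridin-6-yl] (2E,6E)-2,6-dimethylocta-2,6-dienedioate (target)
Conditions: DCC (2.5 equiv), DMAP (0.5 equiv), CH2Cl2, 0 °C to rt
Reagents that add atoms: none
Why: Steglich esterification: each acid is activated by DCC and passed through the acylpyridinium ion to the C6 hydroxyl, whose C–O bond is not broken, so the 6R configuration is retained; the tertiary amines cannot be acylated irreversibly and the E-configured enoates should not isomerise.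

**Compound list**

1 | pent-3-yn-1-ol | CC#CCCO | starting material
2 | pent-3-ynal | CC#CCC=O | intermediate
3 | (3S,4R)-3-methyloct-1-en-6-yn-4-ol | CC#CC[C@@H](O)[C@@H](C)C=C | intermediate
4 | (3S,4R)-3-methyloct-1-en-6-yn-4-yl pivalate | CC#CC[C@@H](OC(=O)C(C)(C)C)[C@@H](C)C=C | intermediate
5 | (5R,6S,6aS)-3,6-dimethyl-2-oxo-1,2,4,5,6,6a-hexahydropentalen-5-yl pivalate | CC(C)(C)C(=O)O[C@@H]1CC2=C(C)C(=O)C[C@H]2[C@@H]1C | intermediate
6 | (1S,2R,3aR,4R,6aR)-1,4-dimethyl-5-oxooctahydropentalen-2-yl pivalate | CC(C)(C)C(=O)O[C@@H]1C[C@@H]2[C@@H](CC(=O)[C@@H]2C)[C@@H]1C | intermediate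
7 | (Z)-N-methyl ketonitrone of 6 (N-methyl syn to the ring CH2) | CC(C)(C)C(=O)O[C@@H]1C[C@@H]2[C@@H](C/C(=[N+](\C)[O-])[C@@H]2C)[C@@H]1C | intermediate
8 | N-methyl spiro-oxaziridine of 6 (N-methyl cis to the ring CH2; both spiro-carbon epimers expected, one drawn) | CC(C)(C)C(=O)O[C@@H]1C[C@@H]2[C@@H](C[C@]3(O[N@]3C)[C@@H]2C)[C@@H]1C | intermediate
9 | (4R,4aR,6R,7S,7aR)-2,4,7-trimethyl-3-oxooctahydro-1H-cyclopenta[c]pyridin-6-yl pivalate | CC(C)(C)C(=O)O[C@@H]1C[C@@H]2[C@@H](CN(C)C(=O)[C@@H]2C)[C@@H]1C | intermediate
10 | (4R,4aS,6R,7S,7aR)-2,4,7-trimethyloctahydro-1H-cyclopenta[c]pyridin-6-ol, (−)-incarvilline | O[C@@H]1C[C@@H]2[C@@H](CN(C)C[C@@H]2C)[C@@H]1C | intermediate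
11 | geranyl acetate | CC(C)=CCC/C(C)=C/COC(C)=O | starting material
12 | (2E,6E)-8-hydroxy-3,7-dimethylocta-2,6-dien-1-yl acetate | OC/C(C)=C/CC/C(C)=C/COC(C)=O | intermediate
13 | (2E,6E)-2,6-dimethylocta-2,6-diene-1,8-diol | OC/C(C)=C/CC/C(C)=C/CO | intermediate
14 | (2E,6E)-2,6-dimethylocta-2,6-dienedial | O=C/C(C)=C/CC/C(C)=C/C=O | intermediate
15 | (2E,6E)-2,6-dimethylocta-2,6-dienedioic acid | OC(=O)/C(C)=C/CC/C(C)=C/C(O)=O | intermediate
16 | bis[(4R,4aS,6R,7S,7aR)-2,4,7-trimethyloctahydro-1H-cyclopenta[c]pyridin-6-yl] (2E,6E)-2,6-dimethylocta-2,6-dienedioate | C/C(=C\C(=O)O[C@@H]1C[C@@H]2[C@@H](CN(C)C[C@@H]2C)[C@@H]1C)CC/C=C(\C)C(=O)O[C@@H]1C[C@@H]2[C@@H](CN(C)C[C@@H]2C)[C@@H]1C | target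

**Step count and risks**

Total steps: 13. Longest linear sequence: 9 steps (steps 1 to 8, then step 13); steps 9 to 12 form the convergent diacid branch.

Steps most likely to fail:

1. Step 7. The nitrone geometry may scramble under irradiation, or the oxaziridine may form without full stereospecificity, so that the methyl-bearing C4 migrates in part. N–O fragmentation back to the ketone and epimerisation at C4 may also compete. Fallback, from 6 and back at 9: kinetic deprotonation of 6 on the methylene side (LDA, THF, −78 °C) and trapping with TMSCl should give the trimethylsilyl enol ether F1. Ozonolysis (O3, CH2Cl2/MeOH, −78 °C, then Me2S) cleaves its C1=C3 bond to the formyl acid F2. Reductive amination with MeNH2 and NaBH(OAc)3 gives the amino acid F3, which is closed with EDC hydrochloride and HOBt to lactam 9. Nitrogen then enters by C–C cleavage and reductive amination instead of by a photochemical shift.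

2. Step 4. Facial selectivity of the alkene insertion may be poor, giving both ring-fusion epimers, and the alkyne–cobalt species may be lost at 70 °C. Fallback, from 4 and back at 5: Cp2Zr(n-Bu)2, generated from Cp2ZrCl2 and n-BuLi (THF, −78 °C to rt), converts the enyne by reversible oxidative cyclisation into the zirconabicycle F4. In F4 the ring-fusion centre can equilibrate to the isomer with methyl and pivaloyloxy on the convex face. CO (1 atm, 0 °C) and then I2 release enone 5. Stereocontrol then rests on thermodynamic equilibration of a metallacycle instead of on a kinetic insertion.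

3. Step 2. The beta,gamma-alkynyl aldehyde may isomerise to the allenyl aldehyde or be lost on concentration before the C–C bond is formed. Any erosion of enantiomeric purity would show up as diastereomers after step 13, because two units are joined there. Fallback, from 1 and back at 3: alcohol 1 is crotylated directly under iridium-catalysed transfer hydrogenation ([Ir(cod)Cl]2, the SEGPHOS enantiomer that gives the 3S,4R product, 4-cyano-3-nitrobenzoic acid, Cs2CO3, but-3-en-2-yl acetate, THF, 90 °C). The aldehyde then exists only transiently at the metal and is never handled; this fallback makes no new compound (F0).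

**Further compounds**

F1 | step 7 | trimethylsilyl enol ether of 6 (C1=C3 enol ether) | CC(C)(C)C(=O)O[C@@H]1C[C@@H]2[C@@H](C=C(O[Si](C)(C)C)[C@@H]2C)[C@@H]1C
F2 | step 7 | 2-[2-formyl-3-methyl-4-(pivaloyloxy)cyclopentyl]propanoic acid (configuration as in 6) | CC(C)(C)C(=O)O[C@@H]1C[C@@H]([C@@H](C)C(=O)O)[C@@H](C=O)[C@@H]1C
F3 | step 7 | 2-[3-methyl-2-[(methylamino)methyl]-4-(pivaloyloxy)cyclopentyl]propanoic acid (configuration as in 6) | CC(C)(C)C(=O)O[C@@H]1C[C@@H]([C@@H](C)C(=O)O)[C@@H](CNC)[C@@H]1C
F4 | step 4 | bis(cyclopentadienyl)zirconabicycle from 4 (Zr bonded to the C1 methylene and to the methyl-bearing alkenyl carbon C4) | CC(C)(C)C(=O)O[C@@H]1CC2=C(C)[Zr](C3C=CC=C3)(C3C=CC=C3)C[C@H]2[C@@H]1C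
F0 | step 2 | none | none
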